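**Plan**

1. Locants: ring A is the butanoyl ring (C1 butanoyl, C2 OH, C3 Me, C4 OMe, C5 CH2, C6 OH) and ring B the acetyl ring (C1' CH2, C2' OH, C3' Me, C4' OH, C5' acetyl, C6' OH); the target has no stereocentre.
2. The retrosynthesis cuts ring B at C1'–C6' and C4'–C5' (cycloaddition with loss of ethylene), then the CH2–C1' bond (enolate alkylation), then on ring A the C5–CH2 bond (formylation), the C4 O–Me bond and the C1–acyl bond (Friedel–Crafts).
3. Enabling feature: C2'(O)–C3'(Me)–C4'(O) with the bridge on C1' is 2-methylcyclohexane-1,3-dione alkylated next to one carbonyl, whose C5 and C6 can leave as ethylene, and C5'(acetyl)–C6'(O) is a 4-alkoxybut-3-yn-2-one.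
4. Forward: ring A is completed first (acylation, O-methylation, formylation, benzylation, CH2Br), joined to the benzyl vinylogous ester of the dione and silylated to a 1-benzyloxy-3-silyloxycyclohexa-1,3-diene; ring B then forms in one operation from this diene and the ynone, and two deprotections finish.
5. The ynone oxygen carries 1-adamantyl instead of a simple alkyl group: it cannot fragment to a ketene by retro-ene loss of an alkene on heating, and acid removes it without chelation. A methyl or ethyl ether at C6' would need a boron halide, whose chelation to the acetyl group is pre-empted by the C4' oxygen and which would endanger the ring A methoxy group.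
6. Stereochemistry: none has to be set; the racemic centre from the alkylation and the bridgeheads of the cycloadduct vanish when ring B becomes aromatic, and the butanoyl ketone travels through diene formation and cycloaddition as its silyl enol ether.

Key step: step 12

**Route**

Step 1
Reactants: 1 2-methylphloroglucinol (2-methylbenzene-1,3,5-triol); 2 butanoyl chloride
Product: 3 1-(2,4,6-trihydroxy-3-methylphenyl)butan-1-one
Conditions: AlCl3, PhNO2, rt to 60 °C; aq HCl
Reagents that add atoms: none
Why: Friedel–Crafts C-acylation of the electron-rich triol, in which the two free ring positions of 1 are equivalent and the first acyl group deactivates the ring against a second.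

Step 2
Reactants: 3 1-(2,4,6-trihydroxy-3-methylphenyl)butan-1-one
Product: 4 1-(2,6-dihydroxy-4-methoxy-3-methylphenyl)butan-1-one (aspidinol)
Conditions: Me2SO4 (1 equiv), K2CO3 (1 equiv), acetone, 0 °C to rt
Reagents that add atoms: dimethyl sulfate, COS(=O)(=O)OC
Why: Williamson O-methylation under limiting base, which should select the hydroxyl para to the carbonyl because it is the most acidic and is not held in a hydrogen bond to the ketone.

Step 3
Reactants: 4 1-(2,6-dihydroxy-4-methoxy-3-methylphenyl)butan-1-one
Product: 5 3-butanoyl-2,4-dihydroxy-6-methoxy-5-methylbenzaldehyde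
Conditions: Cl2CHOMe, TiCl4, CH2Cl2, −10 to 0 °C; then aq HCl
Reagents that add atoms: dichloromethyl methyl ether, COC(Cl)Cl; water, O
Why: Rieche formylation, an electrophilic aromatic substitution at the only free ring position, which lies ortho and para to hydroxyl groups; the α-chloro ether formed is hydrolysed to the aldehyde on work-up.

Step 4
Reactants: 5 3-butanoyl-2,4-dihydroxy-6-methoxy-5-methylbenzaldehyde
Product: 6 2,4-bis(benzyloxy)-3-butanoyl-6-methoxy-5-methylbenzaldehyde
Conditions: BnBr, K2CO3, DMF, 60 °C
Reagents that add atoms: benzyl bromide, BrCc1ccccc1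
Why: Williamson O-benzylation of both chelated phenols in a polar aprotic medium, which favours O- over C-alkylation of the fully substituted ring.

Step 5
Reactants: 6 2,4-bis(benzyloxy)-3-butanoyl-6-methoxy-5-methylbenzaldehyde
Product: 7 1-[2,6-bis(benzyloxy)-3-(hydroxymethyl)-4-methoxy-5-methylphenyl]butan-1-one
Conditions: NaBH4, THF–MeOH, −20 °C
Reagents that add atoms: none
Why: Chemoselective borohydride reduction, since the aldehyde is far more electrophilic than the aryl ketone, which is flanked by two ortho benzyloxy groups and twisted out of conjugation.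

Step 6
Reactants: 7 1-[2,6-bis(benzyloxy)-3-(hydroxymethyl)-4-methoxy-5-methylphenyl]butan-1-one
Product: 8 1-[2,6-bis(benzyloxy)-3-(bromomethyl)-4-methoxy-5-methylphenyl]butan-1-one
Conditions: PBr3, pyridine (cat.), Et2O, 0 °C; used crude at once
Reagents that add atoms: phosphorus tribromide, BrP(Br)Br
Why: Substitution of a benzylic alcohol by bromide through its phosphite ester, fast for this electron-rich benzylic position; the labile bromide is not stored.

Step 7
Reactants: 9 2-methylcyclohexane-1,3-dione
Product: 10 3-(benzyloxy)-2-methylcyclohex-2-en-1-one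
Conditions: BnOH, TsOH·H2O (cat.), toluene, reflux, azeotropic removal of water
Reagents that add atoms: benzyl alcohol, OCc1ccccc1
Why: Acid-catalysed enol etherification of a cyclic 1,3-dione (vinylogous ester formation) driven by removal of water, with only one product possible from the symmetrical dione.

Step 8
Reactants: 10 3-(benzyloxy)-2-methylcyclohex-2-en-1-one; 8 1-[2,6-bis(benzyloxy)-3-(bromomethyl)-4-methoxy-5-methylphenyl]butan-1-one
Product: 12 3-(benzyloxy)-6-{[2,4-bis(benzyloxy)-3-butanoyl-6-methoxy-5-methylphenyl]methyl}-2-methylcyclohex-2-en-1-one (racemic), via lithium dienolate 11 (not isolated)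
Conditions: LiN(iPr)2 (1.45 equiv), 10 (1.5 equiv), THF, −78 °C; then 8 (1 equiv), DMPU, −78 to −30 °C
Reagents that add atoms: none
Why: Stork–Danheiser α'-alkylation, in which kinetic deprotonation of the vinylogous ester at C6 and C-alkylation by the very reactive benzylic bromide, run cold with excess enolate, should outrun proton transfer from the butanoyl CH2; the new centre is racemic and is erased in step 9.

Step 9
Reactants: 12 3-(benzyloxy)-6-{[2,4-bis(benzyloxy)-3-butanoyl-6-methoxy-5-methylphenyl]methyl}-2-methylcyclohex-2-en-1-one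
Product: 14 1-(benzyloxy)-2-methyl-3-(trimethylsilyloxy)-4-{[2,4-bis(benzyloxy)-6-methoxy-5-methyl-3-[(1Z)-1-(trimethylsilyloxy)but-1-en-1-yl]phenyl]methyl}cyclohexa-1,3-diene, via dilithium bis-enolate 13 (not isolated)
Conditions: LiN(iPr)2 (2.5 equiv), THF, −78 to −40 °C; then Me3SiCl, −78 to 0 °C; pentane, filtration under argon
Reagents that add atoms: chlorotrimethylsilane, C[Si](C)(C)Cl
Why: Kinetic double enolisation (butanoyl CH2 first, then the α' C–H of the vinylogous ester, favoured over the γ position under kinetic control) and O-silylation, the standard entry to 1-alkoxy-3-silyloxycyclohexa-1,3-dienes, which also parks the aryl ketone as its (Z)-silyl enol ether.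

Step 10
Reactants: 15 adamantan-1-ol; 16 trichloroethylene
Product: 18 1-{[(E)-1,2-dichloroethenyl]oxy}adamantane, via potassium adamantan-1-olate 17 (not isolated)
Conditions: KH, THF, 0 °C to rt; then Cl2C=CHCl, −50 °C to rt
Reagents that add atoms: none
Why: Base-mediated elimination of trichloroethylene to dichloroacetylene and anti addition of the alkoxide, the usual first stage of ynol ether synthesis from an alcohol, giving the (E)-dichlorovinyl ether.

Step 11
Reactants: 18 1-{[(E)-1,2-dichloroethenyl]oxy}adamantane
Product: 20 4-(adamantan-1-yloxy)but-3-yn-2-one, via lithium alkoxyacetylide 19 (not isolated)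
Conditions: n-BuLi (2.2 equiv), THF, −78 to −40 °C; then MeC(O)N(OMe)Me, −78 to 0 °C; aq NH4Cl
Reagents that add atoms: N-methoxy-N-methylacetamide, CON(C)C(C)=O
Why: Dehydrochlorination and chlorine–lithium exchange give the lithium alkoxyacetylide, which is acylated in a Weinreb ketone synthesis, the chelated tetrahedral adduct preventing a second addition.

Step 12
Reactants: 14 1-(benzyloxy)-2-methyl-3-(trimethylsilyloxy)-4-{[2,4-bis(benzyloxy)-6-methoxy-5-methyl-3-[(1Z)-1-(trimethylsilyloxy)but-1-en-1-yl]phenyl]methyl}cyclohexa-1,3-diene; 20 4-(adamantan-1-yloxy)but-3-yn-2-one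
Product: 23 1-[3-{[3-acetyl-2-(adamantan-1-yloxy)-4-(benzyloxy)-6-hydroxy-5-methylphenyl]methyl}-2,6-bis(benzyloxy)-4-methoxy-5-methylphenyl]butan-1-one, via bicyclo[2.2.2]octadiene cycloadduct 21 (not isolated), via bis-silylated arene 22 (not isolated)
Conditions: toluene, 2,6-di-tert-butyl-4-methylphenol (trace), sealed tube, 110 °C then 150 °C; then 1 M aq HCl, THF, 0 °C
Reagents that add atoms: none
Why: Proposed new method: diene 14, whose HOMO is raised by the 1-benzyloxy and 3-silyloxy groups and is largest at the terminus carrying the ring A-methyl substituent, should add to the acyl-activated triple bond of 20 in a thermal, strongly asynchronous [4+2] cycloaddition to give bicyclo[2.2.2]octadiene 21, which then loses its CH2–CH2 bridge as ethylene in a retro-[4+2] step and is left as arene 22. The closest known reaction type is the Alder–Rickert synthesis of resorcinol derivatives from 1-alkoxy-3-silyloxycyclohexa-1,3-dienes and acetylenic ketones or esters, which has not been shown for an alkoxy-substituted ynone or for a diene substituted at both termini. Ring B is the only ring closed; it forms by intermolecular [4+2] cycloaddition that makes C1'–C6' and C4'–C5' and becomes aromatic on cycloreversion, so the two bridgehead centres of 21 disappear and no stereocentre has to be controlled. The selectivity needed is regiochemical, and both partners are polarised to match: the nucleophilic diene terminus should bond to the oxygen-bearing β-carbon of the ynone, which places the acetyl group between the two ether oxygens. The adamantyl ether cannot lose an alkene by retro-ene fragmentation, so the ynone should survive temperatures at which simple alkyl ynol ethers give ketenes, and the two-stage heating lets the diene be consumed before [1,5]-hydrogen shifts become fast. Dilute acid finally hydrolyses the aryl silyl ether and the silyl enol ether of the butanoyl group.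

Step 13
Reactants: 23 1-[3-{[3-acetyl-2-(adamantan-1-yloxy)-4-(benzyloxy)-6-hydroxy-5-methylphenyl]methyl}-2,6-bis(benzyloxy)-4-methoxy-5-methylphenyl]butan-1-one
Product: 24 1-[3-{[3-acetyl-4-(benzyloxy)-2,6-dihydroxy-5-methylphenyl]methyl}-2,6-bis(benzyloxy)-4-methoxy-5-methylphenyl]butan-1-one
Conditions: CF3CO2H–CH2Cl2 (1:1), 0 °C to rt
Reagents that add atoms: none
Why: Acidolysis of a tertiary-alkyl aryl ether by an SN1 path through the 1-adamantyl cation, captured as its trifluoroacetate, should free the C6' phenol while the methyl and benzyl ethers, which do not ionise in this way, stay in place.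

Step 14
Reactants: 24 1-[3-{[3-acetyl-4-(benzyloxy)-2,6-dihydroxy-5-methylphenyl]methyl}-2,6-bis(benzyloxy)-4-methoxy-5-methylphenyl]butan-1-one
Product: 25 1-[3-[(3-acetyl-2,4,6-trihydroxy-5-methylphenyl)methyl]-2,6-dihydroxy-4-methoxy-5-methylphenyl]butan-1-one (CNP0258463.0)
Conditions: H2 (1 atm), 10% Pd/C, EtOAc–MeOH, rt
Reagents that add atoms: none
Why: Hydrogenolysis of the three benzyl aryl ethers over Pd/C under neutral conditions should leave the methyl ether, the hydrogen-bonded aryl ketones and the diarylmethane bridge untouched.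

**Compound list**

1 | 2-methylphloroglucinol (2-methylbenzene-1,3,5-triol) | Cc1c(O)cc(O)cc1O | starting material
2 | butanoyl chloride | CCCC(Cl)=O | starting material
3 | 1-(2,4,6-trihydroxy-3-methylphenyl)butan-1-one | CCCC(=O)c1c(O)c(C)c(O)cc1O | intermediate
4 | 1-(2,6-dihydroxy-4-methoxy-3-methylphenyl)butan-1-one (aspidinol) | CCCC(=O)c1c(O)c(C)c(OC)cc1O | intermediate
5 | 3-butanoyl-2,4-dihydroxy-6-methoxy-5-methylbenzaldehyde | CCCC(=O)c1c(O)c(C)c(OC)c(C=O)c1O | intermediate
6 | 2,4-bis(benzyloxy)-3-butanoyl-6-methoxy-5-methylbenzaldehyde | CCCC(=O)c1c(OCc2ccccc2)c(C)c(OC)c(C=O)c1OCc1ccccc1 | intermediate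
7 | 1-[2,6-bis(benzyloxy)-3-(hydroxymethyl)-4-methoxy-5-methylphenyl]butan-1-one | CCCC(=O)c1c(OCc2ccccc2)c(C)c(OC)c(CO)c1OCc1ccccc1 | intermediate
8 | 1-[2,6-bis(benzyloxy)-3-(bromomethyl)-4-methoxy-5-methylphenyl]butan-1-one | CCCC(=O)c1c(OCc2ccccc2)c(C)c(OC)c(CBr)c1OCc1ccccc1 | intermediate
9 | 2-methylcyclohexane-1,3-dione | CC1C(=O)CCCC1=O | starting material
10 | 3-(benzyloxy)-2-methylcyclohex-2-en-1-one | CC1=C(OCc2ccccc2)CCCC1=O | intermediate
11 | lithium 5-(benzyloxy)-6-methylcyclohexa-1,5-dien-1-olate (not isolated) | [Li]OC1=CCCC(OCc2ccccc2)=C1C | intermediate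
12 | 3-(benzyloxy)-6-{[2,4-bis(benzyloxy)-3-butanoyl-6-methoxy-5-methylphenyl]methyl}-2-methylcyclohex-2-en-1-one, racemic | O=C1C(C)=C(OCc2ccccc2)CCC1Cc1c(OC)c(C)c(OCc2ccccc2)c(C(=O)CCC)c1OCc1ccccc1 | intermediate
13 | dilithium bis-enolate of 12: ring dienolate and (Z)-enolate of the butanoyl group (not isolated) | CC/C=C(\O[Li])c1c(OCc2ccccc2)c(C)c(OC)c(CC2=C(O[Li])C(C)=C(OCc3ccccc3)CC2)c1OCc1ccccc1 | intermediate
14 | 1-(benzyloxy)-2-methyl-3-(trimethylsilyloxy)-4-{[2,4-bis(benzyloxy)-6-methoxy-5-methyl-3-[(1Z)-1-(trimethylsilyloxy)but-1-en-1-yl]phenyl]methyl}cyclohexa-1,3-diene | CC/C=C(\O[Si](C)(C)C)c1c(OCc2ccccc2)c(C)c(OC)c(CC2=C(O[Si](C)(C)C)C(C)=C(OCc3ccccc3)CC2)c1OCc1ccccc1 | intermediate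
15 | adamantan-1-ol | OC12CC3CC(CC(C3)C1)C2 | starting material
16 | trichloroethylene | ClC=C(Cl)Cl | starting material
17 | potassium adamantan-1-olate (not isolated) | [K+].[O-]C12CC3CC(CC(C3)C1)C2 | intermediate
18 | 1-{[(E)-1,2-dichloroethenyl]oxy}adamantane | Cl/C=C(/Cl)OC12CC3CC(CC(C3)C1)C2 | intermediate
19 | lithium 2-(adamantan-1-yloxy)ethyn-1-ide (not isolated) | [Li]C#COC12CC3CC(CC(C3)C1)C2 | intermediate
20 | 4-(adamantan-1-yloxy)but-3-yn-2-one | CC(=O)C#COC12CC3CC(CC(C3)C1)C2 | intermediate
21 | cycloadduct, racemic, single relative configuration fixed by the bicycle: 2-acetyl-3-(adamantan-1-yloxy)-1-(benzyloxy)-6-methyl-5-(trimethylsilyloxy)bicyclo[2.2.2]octa-2,5-diene carrying at C4 the ring A-methyl group of 14 (not isolated) | CC/C=C(\O[Si](C)(C)C)c1c(OCc2ccccc2)c(C)c(OC)c(CC23CCC(OCc4ccccc4)(C(C)=C2O[Si](C)(C)C)C(C(C)=O)=C3OC23CC4CC(CC(C4)C2)C3)c1OCc1ccccc1 | intermediate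
22 | bis-silylated arene: 23 with C2'–OSiMe3 and the butanoyl group as its (Z)-trimethylsilyl enol ether (not isolated) | CC/C=C(\O[Si](C)(C)C)c1c(OCc2ccccc2)c(C)c(OC)c(Cc2c(O[Si](C)(C)C)c(C)c(OCc3ccccc3)c(C(C)=O)c2OC23CC4CC(CC(C4)C2)C3)c1OCc1ccccc1 | intermediate
23 | 1-[3-{[3-acetyl-2-(adamantan-1-yloxy)-4-(benzyloxy)-6-hydroxy-5-methylphenyl]methyl}-2,6-bis(benzyloxy)-4-methoxy-5-methylphenyl]butan-1-one | CCCC(=O)c1c(OCc2ccccc2)c(C)c(OC)c(Cc2c(O)c(C)c(OCc3ccccc3)c(C(C)=O)c2OC23CC4CC(CC(C4)C2)C3)c1OCc1ccccc1 | intermediate
24 | 1-[3-{[3-acetyl-4-(benzyloxy)-2,6-dihydroxy-5-methylphenyl]methyl}-2,6-bis(benzyloxy)-4-methoxy-5-methylphenyl]butan-1-one | CCCC(=O)c1c(OCc2ccccc2)c(C)c(OC)c(Cc2c(O)c(C)c(OCc3ccccc3)c(C(C)=O)c2O)c1OCc1ccccc1 | intermediate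
25 | 1-[3-[(3-acetyl-2,4,6-trihydroxy-5-methylphenyl)methyl]-2,6-dihydroxy-4-methoxy-5-methylphenyl]butan-1-one (CNP0258463.0) | CCCC(=O)c1c(O)c(C)c(OC)c(Cc2c(O)c(C)c(O)c(C(C)=O)c2O)c1O | target

**Count**

Total steps: 14. Longest linear sequence: 11 steps (steps 1–6, 8, 9, 12, 13, 14).

**Steps most likely to fail, and fallbacks**

Step 12 (proposed new method). The cycloaddition of a donor–acceptor ynone to a diene substituted at both termini may be slower than thermal isomerisation of the diene by [1,5]-hydrogen shift or self-condensation of the ynone, and bond formation could occur in the opposite orientation. The fallback gives up the ring construction and uses known chemistry, setting out from 1 and 4 and returning at 25. Friedel–Crafts acetylation of 1 (acetyl chloride, AlCl3, PhNO2) gives 1-(2,4,6-trihydroxy-3-methylphenyl)ethan-1-one F1. Compound 4 and an excess of F1 are then joined at their single free ring positions with aqueous formaldehyde in dilute aqueous KOH at 0 °C, the classical methylene bridging of acylphloroglucinols. The crossed product is 25 itself, to be separated by chromatography from the two symmetrical dimers.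

Step 8. Proton transfer from the butanoyl CH2 of the bromide to the basic dienolate, and ionisation with self-condensation of the electron-rich benzylic bromide, may compete with C-alkylation. The fallback sets out from 10 and 8 and returns at 12. Vinylogous ester 10 is converted with LiN(iPr)2 and Me3SiCl into 1-(benzyloxy)-2-methyl-3-(trimethylsilyloxy)cyclohexa-1,3-diene F2. This neutral enol ether is alkylated by 8 under ZnBr2 catalysis in CH2Cl2 at −40 °C, an SN1-type alkylation of a silyl enol ether by an ionisable benzylic halide. The lability of the bromide then becomes an advantage and no strong base meets the butanoyl group.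

Step 9. Deprotonation at the hindered tertiary α' position may be slow enough for γ-deprotonation and formation of the linear dienol ether to intervene, or silylation may stay incomplete. The fallback fixes the enolate position by conjugate reduction instead of deprotonation; it sets out from 6 and 10 (replacing steps 5, 6, 8 and 9) and returns at 23.
- Lithium dienolate 11 is added to aldehyde 6 at −78 °C to give 3-(benzyloxy)-6-{[2,4-bis(benzyloxy)-3-butanoyl-6-methoxy-5-methylphenyl](hydroxy)methyl}-2-methylcyclohex-2-en-1-one F3.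
- Mesylation and elimination (MsCl, Et3N; then DBU) give (6E)-3-(benzyloxy)-6-{[2,4-bis(benzyloxy)-3-butanoyl-6-methoxy-5-methylphenyl]methylidene}-2-methylcyclohex-2-en-1-one F4.
- 1,4-Hydrosilylation of the exocyclic enone (Et3SiH, RhCl(PPh3)3 cat., toluene, 60 °C) places the silyl enol ether regiospecifically and leaves the hindered butanoyl ketone free, giving 1-[2,6-bis(benzyloxy)-3-{[4-(benzyloxy)-3-methyl-2-(triethylsilyloxy)cyclohexa-1,3-dien-1-yl]methyl}-4-methoxy-5-methylphenyl]butan-1-one F5.
- F5 enters the conditions of step 12 in place of 14 and passes through the triethylsilyl analogue of the cycloadduct with a free butanoyl group F6 and the triethylsilyl analogue of the arene with a free butanoyl group F7.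
- The same acidic work-up then gives 23.

**Further compounds**

F1 | step 12 | 1-(2,4,6-trihydroxy-3-methylphenyl)ethan-1-one | CC(=O)c1c(O)c(C)c(O)cc1O
F2 | step 8 | 1-(benzyloxy)-2-methyl-3-(trimethylsilyloxy)cyclohexa-1,3-diene | CC1=C(OCc2ccccc2)CCC=C1O[Si](C)(C)C
F3 | step 9 | 3-(benzyloxy)-6-{[2,4-bis(benzyloxy)-3-butanoyl-6-methoxy-5-methylphenyl](hydroxy)methyl}-2-methylcyclohex-2-en-1-one, mixture of racemic diastereomers | O=C1C(C)=C(OCc2ccccc2)CCC1C(O)c1c(OC)c(C)c(OCc2ccccc2)c(C(=O)CCC)c1OCc1ccccc1
F4 | step 9 | (6E)-3-(benzyloxy)-6-{[2,4-bis(benzyloxy)-3-butanoyl-6-methoxy-5-methylphenyl]methylidene}-2-methylcyclohex-2-en-1-one | O=C1C(C)=C(OCc2ccccc2)CC/C1=C\c1c(OC)c(C)c(OCc2ccccc2)c(C(=O)CCC)c1OCc1ccccc1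
F5 | step 9 | 1-[2,6-bis(benzyloxy)-3-{[4-(benzyloxy)-3-methyl-2-(triethylsilyloxy)cyclohexa-1,3-dien-1-yl]methyl}-4-methoxy-5-methylphenyl]butan-1-one | CCCC(=O)c1c(OCc2ccccc2)c(C)c(OC)c(CC2=C(O[Si](CC)(CC)CC)C(C)=C(OCc3ccccc3)CC2)c1OCc1ccccc1
F6 | step 9 | triethylsilyl analogue of cycloadduct 21 with a free butanoyl group, racemic | CCCC(=O)c1c(OCc2ccccc2)c(C)c(OC)c(CC23CCC(OCc4ccccc4)(C(C)=C2O[Si](CC)(CC)CC)C(C(C)=O)=C3OC23CC4CC(CC(C4)C2)C3)c1OCc1ccccc1
F7 | step 9 | triethylsilyl analogue of arene 22 with a free butanoyl group | CCCC(=O)c1c(OCc2ccccc2)c(C)c(OC)c(Cc2c(O[Si](CC)(CC)CC)c(C)c(OCc3ccccc3)c(C(C)=O)c2OC23CC4CC(CC(C4)C2)C3)c1OCc1ccccc1
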